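The cyclohexene ring (C5–C6–C7–C8=C9–C10, C5 the spiro carbon, spiro[4.5]decene locants) is read as a latent 1,5-keto-aldehyde: the C8=C9 double bond next to the C7 oxygen is opened to a C9 aldehyde and a C7 ethyl ketone, both on CH2 arms of C5. One operation (enol-ether hydrolysis, carbonyl-directed gold hydration of a but-2-ynyl arm, intramolecular aldol condensation) closes this ring last, as a 2-methylcyclohexenone. The precursor is a cyclopentane with a 2-methoxyvinyl and a but-2-ynyl group on its quaternary carbon. Its stereocentres are bought with nepetalactone, and the spiro centre is relayed from them by convex-face lactone alkylation. The butenolide is attached afterwards as an intact ring.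

Key step: step 6

Assumption: cis,trans-nepetalactone 1, the main lactone of catnip oil, is taken as a purchasable single stereoisomer. Its C4a and C7 map onto C4 and C1 of the target, and its C7a becomes the spiro carbon C5.

Step 1
Reactants: 1 (4aS,7S,7aR)-nepetalactone
Product: 2 (4S,4aR,7S,7aR)-dihydronepetalactone
Conditions: H2 (1 atm), 10% Pd/C, EtOAc, rt
Reagents that add atoms: none
Why: Catalytic hydrogenation of the enol-lactone C3=C4 bond should deliver hydrogen to the convex face of the cis-fused bicycle (syn to H-4a and H-7a), which sets C4 as S, the future side-chain methyl stereocentre.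

Step 2
Reactants: 2 (4S,4aR,7S,7aR)-dihydronepetalactone; 3 1-bromobut-2-yne
Product: 4 7a-(but-2-ynyl) lactone
Conditions: LDA (commercial solution), THF, −78 °C; then 3, DMPU, −78 → 0 °C
Reagents that add atoms: 1-bromobut-2-yne (3), CC#CCBr
Why: Alkylation of the lithium lactone enolate with a propargylic bromide (SN2) should occur on the convex face so that the cis ring fusion is kept, which fixes the quaternary carbon (future C5) with the butynyl arm anti and the lactone carbonyl syn to C4 of the lactone.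

Step 3
Reactants: 4 7a-(but-2-ynyl) lactone
Product: 5 lactol (both anomers)
Conditions: DIBAL-H, CH2Cl2, −78 °C; Rochelle salt work-up
Reagents that add atoms: none
Why: DIBAL-H reduction of a lactone at −78 °C should stop at the lactol because the tetrahedral aluminium alkoxide survives until work-up, and the internal alkyne is inert to it.

Step 4
Reactants: 5 lactol; 6 (methoxymethyl)triphenylphosphonium chloride
Product: 7 hydroxy enol ether (E/Z mixture)
Conditions: 6, t-BuOK, THF, 0 °C; then 5, 0 → 40 °C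
Reagents that add atoms: (methoxymethyl)triphenylphosphonium chloride (6), COC[P+](c1ccccc1)(c1ccccc1)c1ccccc1.[Cl-]
Why: Wittig methoxymethylenation of the open hydroxy-aldehyde tautomer of the lactol adds the carbon that becomes C9, turns the former lactone carbon into the future C10 methylene and frees the primary alcohol; the enol-ether geometry is irrelevant.

Step 5
Reactants: 7 hydroxy enol ether; 8 tert-butyl(chloro)diphenylsilane
Product: 9 TBDPS ether
Conditions: TBDPSCl, imidazole, CH2Cl2, rt
Reagents that add atoms: tert-butyl(chloro)diphenylsilane (8), CC(C)(C)[Si](Cl)(c1ccccc1)c1ccccc1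
Why: Standard silylation of the only hydroxyl group gives an acid-tolerant silyl ether that keeps the side-chain oxygen distinct from the ring oxygen introduced later.

Step 6
Reactants: 9 TBDPS ether
Product: 12 spiro enone, via ynal 10 (not isolated), via keto-aldehyde 11 (not isolated)
Conditions: Ph3PAuNTf2 (3 mol %), TsOH·H2O (0.2 equiv), 1,4-dioxane–H2O (10:1), rt → 80 °C
Reagents that add atoms: water, O
Why: Acid hydrolyses the enol ether to aldehyde 10; cationic gold(I) then activates the alkyne, the aldehyde (hydrate) oxygen attacks its proximal carbon in a 6-exo-dig sense and protodeauration/hydrolysis gives the 1,5-keto-aldehyde 11, whose ethyl-ketone enol (C8) adds to the protonated C9 aldehyde and loses water to the conjugated enone. The closest known reaction types are the carbonyl-assisted gold-catalysed Markovnikov hydration of alkynes and the Robinson-type intramolecular aldol condensation of 1,5-dicarbonyls, together a hydrative alkyne–aldehyde cyclisation. The six-membered ring is closed by a 6-(enolendo)-exo-trig aldol addition that forms the C8–C9 bond. No new stereocentre is formed, and the quaternary C5 set in step 2 cannot epimerise. The step needs regioselective hydration (oxygen at C7, not C8), secured by six-membered oxygen delivery from the C9 carbonyl and by the gem-disubstitution at C5, and a single aldol mode, secured because every other enol/carbonyl pairing would close a four-membered ring.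

Step 7
Reactants: 12 spiro enone
Product: 13 (7S)-allylic alcohol
Conditions: (R)-Me-CBS (0.3 equiv), catecholborane, toluene, −78 °C
Reagents that add atoms: none
Why: Corey–Bakshi–Shibata 1,2-reduction, with the α-methyl-alkenyl side as the large group, should give the (7S)-alcohol under catalyst control with (R)-Me-CBS (the sense that turns acetophenone into (S)-1-phenylethanol) and without conjugate reduction.

Step 8
Reactants: 13 (7S)-allylic alcohol; 14 3-phenylpropanoyl chloride
Product: 15 silyl ether ester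
Conditions: 14, pyridine, DMAP (cat.), CH2Cl2, 0 °C → rt
Reagents that add atoms: 3-phenylpropanoyl chloride (14), O=C(Cl)CCc1ccccc1
Why: DMAP-catalysed acylation of the secondary allylic alcohol with the acid chloride should form the ester with retention at C7.

Step 9
Reactants: 15 silyl ether ester
Product: 16 primary alcohol
Conditions: HF·pyridine, THF, 0 °C → rt
Reagents that add atoms: none
Why: Fluoride-mediated Si–O cleavage should free the primary alcohol without touching the allylic ester.

Step 10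
Reactants: 16 primary alcohol
Product: 17 aldehyde
Conditions: Dess–Martin periodinane, NaHCO3, CH2Cl2, 0 °C
Reagents that add atoms: none
Why: Dess–Martin oxidation under buffered, non-basic conditions should give the α-branched aldehyde without epimerising its α-stereocentre.

Step 11
Reactants: 17 aldehyde; 18 3-methylfuran-2(5H)-one
Product: 21 target, via silyloxyfuran 19 (not isolated), via silyl aldol adduct 20 (not isolated)
Conditions: 18, TBSOTf, i-Pr2NEt, CH2Cl2, 0 °C; then 17, −78 → 0 °C; then DBU, rt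
Reagents that add atoms: 3-methylfuran-2(5H)-one (18), CC1=CCOC1=O; tert-butyldimethylsilyl triflate, CC(C)(C)[Si](C)(C)OS(=O)(=O)C(F)(F)F (its silyl group is carried only by 19 and 20)
Why: Vinylogous Mukaiyama aldol addition of the in-situ silyloxyfuran at its γ-carbon, then DBU-induced E1cB loss of silanolate, should give the thermodynamically preferred (Z)-γ-ylidene butenolide (chain cis to the ring oxygen); the butenolide ring is brought in intact.

Compound list
1 | (4aS,7S,7aR)-nepetalactone, (4aS,7S,7aR)-4,7-dimethyl-5,6,7,7a-tetrahydrocyclopenta[c]pyran-1(4aH)-one | O=C1OC=C(C)[C@H]2CC[C@H](C)[C@@H]12 | starting material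
2 | (4S,4aR,7S,7aR)-dihydronepetalactone, (4S,4aR,7S,7aR)-4,7-dimethylhexahydrocyclopenta[c]pyran-1(3H)-one | O=C1OC[C@@H](C)[C@H]2CC[C@H](C)[C@@H]12 | intermediate
3 | 1-bromobut-2-yne | CC#CCBr | starting material
4 | (4S,4aR,7S,7aR)-7a-(but-2-yn-1-yl)-4,7-dimethylhexahydrocyclopenta[c]pyran-1(3H)-one | O=C1OC[C@@H](C)[C@H]2CC[C@H](C)[C@@]12CC#CC | intermediate
5 | (4S,4aR,7S,7aR)-7a-(but-2-yn-1-yl)-4,7-dimethyloctahydrocyclopenta[c]pyran-1-ol (lactol, both anomers) | OC1OC[C@@H](C)[C@H]2CC[C@H](C)[C@@]12CC#CC | intermediate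
6 | (methoxymethyl)triphenylphosphonium chloride | COC[P+](c1ccccc1)(c1ccccc1)c1ccccc1.[Cl-] | starting material
7 | (2S)-2-[(1R,2R,3S)-2-(but-2-yn-1-yl)-2-(2-methoxyethenyl)-3-methylcyclopentyl]propan-1-ol (E/Z mixture) | OC[C@@H](C)[C@H]1CC[C@H](C)[C@@]1(CC#CC)C=COC | intermediate
8 | tert-butyl(chloro)diphenylsilane | CC(C)(C)[Si](Cl)(c1ccccc1)c1ccccc1 | starting material
9 | tert-butyl{[(2S)-2-[(1R,2R,3S)-2-(but-2-yn-1-yl)-2-(2-methoxyethenyl)-3-methylcyclopentyl]propyl]oxy}diphenylsilane (E/Z mixture) | CC(C)(C)[Si](OC[C@@H](C)[C@H]1CC[C@H](C)[C@@]1(CC#CC)C=COC)(c1ccccc1)c1ccccc1 | intermediate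
10 | 2-[(1R,2R,5S)-1-(but-2-yn-1-yl)-2-[(2S)-1-{[tert-butyl(diphenyl)silyl]oxy}propan-2-yl]-5-methylcyclopentyl]acetaldehyde | CC(C)(C)[Si](OC[C@@H](C)[C@H]1CC[C@H](C)[C@@]1(CC#CC)CC=O)(c1ccccc1)c1ccccc1 | intermediate
11 | 2-[(1S,2R,5S)-2-[(2S)-1-{[tert-butyl(diphenyl)silyl]oxy}propan-2-yl]-5-methyl-1-(2-oxobutyl)cyclopentyl]acetaldehyde | CC(C)(C)[Si](OC[C@@H](C)[C@H]1CC[C@H](C)[C@@]1(CC(=O)CC)CC=O)(c1ccccc1)c1ccccc1 | intermediate
12 | (1S,4R,5S)-4-[(2S)-1-{[tert-butyl(diphenyl)silyl]oxy}propan-2-yl]-1,8-dimethylspiro[4.5]dec-8-en-7-one | CC(C)(C)[Si](OC[C@@H](C)[C@H]1CC[C@H](C)[C@@]12CC=C(C)C(=O)C2)(c1ccccc1)c1ccccc1 | intermediate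
13 | (1S,4R,5S,7S)-4-[(2S)-1-{[tert-butyl(diphenyl)silyl]oxy}propan-2-yl]-1,8-dimethylspiro[4.5]dec-8-en-7-ol | CC(C)(C)[Si](OC[C@@H](C)[C@H]1CC[C@H](C)[C@@]12CC=C(C)[C@@H](O)C2)(c1ccccc1)c1ccccc1 | intermediate
14 | 3-phenylpropanoyl chloride | O=C(Cl)CCc1ccccc1 | starting material
15 | (1S,4R,5S,7S)-4-[(2S)-1-{[tert-butyl(diphenyl)silyl]oxy}propan-2-yl]-1,8-dimethylspiro[4.5]dec-8-en-7-yl 3-phenylpropanoate | CC(C)(C)[Si](OC[C@@H](C)[C@H]1CC[C@H](C)[C@@]12CC=C(C)[C@@H](OC(=O)CCc3ccccc3)C2)(c1ccccc1)c1ccccc1 | intermediate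
16 | (1S,4R,5S,7S)-4-[(2S)-1-hydroxypropan-2-yl]-1,8-dimethylspiro[4.5]dec-8-en-7-yl 3-phenylpropanoate | OC[C@@H](C)[C@H]1CC[C@H](C)[C@@]12CC=C(C)[C@@H](OC(=O)CCc3ccccc3)C2 | intermediate
17 | (1S,4R,5S,7S)-1,8-dimethyl-4-[(2S)-1-oxopropan-2-yl]spiro[4.5]dec-8-en-7-yl 3-phenylpropanoate | O=C[C@@H](C)[C@H]1CC[C@H](C)[C@@]12CC=C(C)[C@@H](OC(=O)CCc3ccccc3)C2 | intermediate
18 | 3-methylfuran-2(5H)-one | CC1=CCOC1=O | starting material
19 | tert-butyldimethyl[(3-methylfuran-2-yl)oxy]silane | Cc1ccoc1O[Si](C)(C)C(C)(C)C | intermediate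
20 | (1S,4R,5S,7S)-4-[(2S)-1-{[tert-butyl(dimethyl)silyl]oxy}-1-(4-methyl-5-oxo-2,5-dihydrofuran-2-yl)propan-2-yl]-1,8-dimethylspiro[4.5]dec-8-en-7-yl 3-phenylpropanoate (mixture at the two new centres) | CC1=CC(OC1=O)C(O[Si](C)(C)C(C)(C)C)[C@@H](C)[C@H]2CC[C@H](C)[C@@]23CC=C(C)[C@@H](OC(=O)CCc4ccccc4)C3 | intermediate
21 | (1S,4R,5S,7S)-1,8-dimethyl-4-{(2S)-1-[(2Z)-4-methyl-5-oxofuran-2(5H)-ylidene]propan-2-yl}spiro[4.5]dec-8-en-7-yl 3-phenylpropanoate | CC1=C/C(=C/[C@@H](C)[C@H]2CC[C@H](C)[C@@]23CC=C(C)[C@@H](OC(=O)CCc2ccccc2)C3)OC1=O | target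

Total step count: 11. Longest linear sequence: 11 steps (1 → 21); compounds 3, 6, 8, 14 and 18 are purchased.

Steps most likely to fail

Step 6 (key step). The gold hydration may lose regiocontrol, with water adding at the methyl-bearing alkyne carbon, or the cascade may stall at a cyclic enol ether or 4H-pyran before the aldol condensation. The fallback installs the ketone while the lactone can direct it. It sets out from lactone 4, which is hydrated with an Au(III) or Hg(II) catalyst in aqueous acetonitrile; here the lactone carbonyl delivers oxygen by 5-exo-dig attack, giving the γ-keto lactone (4S,4aR,7S,7aR)-4,7-dimethyl-7a-(2-oxobutyl)hexahydrocyclopenta[c]pyran-1(3H)-one F1. The ketone is masked as the dioxolane F2 (ethylene glycol, TsOH, benzene, water removal). DIBAL-H reduction gives the lactol F3, methoxymethylenation gives the hydroxy enol ether F4, and silylation gives the TBDPS ether F5. Aqueous HCl in THF then unmasks aldehyde and ketone together to give 11, which is condensed with TsOH in toluene at 80 °C, so that the route is rejoined at 12.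

Step 4. Ring-opening of the hindered lactol and attack on an aldehyde attached to a fully substituted carbon may be slower than decomposition of the ylide. The fallback avoids the lactol. It sets out from 4, which is reduced with LiAlH4 (THF, 0 °C) to the diol F6. The less hindered primary alcohol is silylated selectively (TBDPSCl, imidazole, 0 °C) to the mono-silyl ether F7. Dess–Martin oxidation of the remaining neopentyl alcohol gives the free aldehyde F8, and Wittig methoxymethylenation of this open aldehyde (Ph3P=CHOMe, THF, rt → reflux) gives 9 directly, where the route is rejoined.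

Step 7. Catalyst control may be eroded by an opposing facial bias of the spiro-fused cyclopentane, leading to poor selectivity at C7. The fallback makes the esterification stereoinvertive, so that both epimers converge. It sets out from 12, which is reduced with (S)-Me-CBS and catecholborane (or under Luche conditions if the intrinsic bias points that way) to the (7R)-alcohol F9. Mitsunobu esterification of F9 with 3-phenylpropanoic acid (PPh3, DIAD, THF, 0 °C) proceeds with inversion and gives 15, where the route is rejoined. Any (7S)-alcohol 13 in the mixture is acylated as in step 8.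

Further compounds
F1 | step 6 | (4S,4aR,7S,7aR)-4,7-dimethyl-7a-(2-oxobutyl)hexahydrocyclopenta[c]pyran-1(3H)-one | O=C1OC[C@@H](C)[C@H]2CC[C@H](C)[C@@]12CC(=O)CC
F2 | step 6 | (4S,4aR,7S,7aR)-7a-[(2-ethyl-1,3-dioxolan-2-yl)methyl]-4,7-dimethylhexahydrocyclopenta[c]pyran-1(3H)-one | O=C1OC[C@@H](C)[C@H]2CC[C@H](C)[C@@]12CC3(CC)OCCO3
F3 | step 6 | (4S,4aR,7S,7aR)-7a-[(2-ethyl-1,3-dioxolan-2-yl)methyl]-4,7-dimethyloctahydrocyclopenta[c]pyran-1-ol (lactol, both anomers) | OC1OC[C@@H](C)[C@H]2CC[C@H](C)[C@@]12CC3(CC)OCCO3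
F4 | step 6 | (2S)-2-[(1R,2R,3S)-2-[(2-ethyl-1,3-dioxolan-2-yl)methyl]-2-(2-methoxyethenyl)-3-methylcyclopentyl]propan-1-ol (E/Z mixture) | OC[C@@H](C)[C@H]1CC[C@H](C)[C@@]1(CC2(CC)OCCO2)C=COC
F5 | step 6 | tert-butyl{[(2S)-2-[(1R,2R,3S)-2-[(2-ethyl-1,3-dioxolan-2-yl)methyl]-2-(2-methoxyethenyl)-3-methylcyclopentyl]propyl]oxy}diphenylsilane (E/Z mixture) | CC(C)(C)[Si](OC[C@@H](C)[C@H]1CC[C@H](C)[C@@]1(CC2(CC)OCCO2)C=COC)(c1ccccc1)c1ccccc1
F6 | step 4 | (2S)-2-[(1R,2R,3S)-2-(but-2-yn-1-yl)-2-(hydroxymethyl)-3-methylcyclopentyl]propan-1-ol | OC[C@@H](C)[C@H]1CC[C@H](C)[C@@]1(CC#CC)CO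
F7 | step 4 | [(1R,2R,5S)-1-(but-2-yn-1-yl)-2-[(2S)-1-{[tert-butyl(diphenyl)silyl]oxy}propan-2-yl]-5-methylcyclopentyl]methanol | CC(C)(C)[Si](OC[C@@H](C)[C@H]1CC[C@H](C)[C@@]1(CC#CC)CO)(c1ccccc1)c1ccccc1
F8 | step 4 | (1R,2R,5S)-1-(but-2-yn-1-yl)-2-[(2S)-1-{[tert-butyl(diphenyl)silyl]oxy}propan-2-yl]-5-methylcyclopentane-1-carbaldehyde | CC(C)(C)[Si](OC[C@@H](C)[C@H]1CC[C@H](C)[C@@]1(CC#CC)C=O)(c1ccccc1)c1ccccc1
F9 | step 7 | (1S,4R,5S,7R)-4-[(2S)-1-{[tert-butyl(diphenyl)silyl]oxy}propan-2-yl]-1,8-dimethylspiro[4.5]dec-8-en-7-ol | CC(C)(C)[Si](OC[C@@H](C)[C@H]1CC[C@H](C)[C@@]12CC=C(C)[C@H](O)C2)(c1ccccc1)c1ccccc1
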